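**Retrosynthetic overview**
1. Target 40 ⇐ tris-TBS ether 39 by desilylation.
2. 39 ⇐ seco amidoquinone–dienyl diketone 36: one-pot silylation, macrocyclising Diels–Alder reaction and MnO2 aromatisation close ring B (phenol ring) and ring C (29-membered ansa ring) together; ring A is already there as the benzoquinone.
3. 36 ⇐ Stille union (C5–C6) of vinyl iodide 25 with Z,Z-dienylstannane 33, then phenol → quinone and C23 carbinol → ketone.
4. 25 ⇐ two aldol unions (C9–C10: ketone 13 + aldehyde 19; C23–C5': enal 23 + 3-methylbut-3-en-2-one); 13 ⇐ (S)-Roche ester by crotylboration, Still–Gennari olefination, two cross-metatheses and an allylboration.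
5. Ring order: A (from 2-amino-3-chlorophenol, oxidised late), then B and C in the same operation.

**Assumptions and conventions**
- The target is taken exactly as the SMILES gives it: 2Z,4Z,6E,12E,16E,21Z and 8S,9S,15S,18S,19S,20S. Chain locants run from C1 (amide carbonyl) to C23 (aryl ketone); C5'–C8' are the four carbons of 12 that become ring B positions 5–8.
- (Z)-3-Iodoacrylic acid and 2-amino-3-chlorophenol are taken as purchasable.
- The C23 carbinol of 25, 34 and 35 is an epimer mixture, removed by oxidation in step 25.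

**Route**

Step 1
Reactants: 1 methyl (S)-3-hydroxy-2-methylpropanoate
Product: 2 methyl (S)-2-methyl-3-(triethylsilyloxy)propanoate
Conditions: Et3SiCl, imidazole, CH2Cl2, 0 °C
Reagents that add atoms: chlorotriethylsilane, CC[Si](Cl)(CC)CC
Why: Standard silylation of a primary alcohol; TES is chosen because step 5 can oxidise it off directly, and the stereocentre (future C20) is untouched.

Step 2
Reactants: 2 methyl (S)-2-methyl-3-(triethylsilyloxy)propanoate
Product: 3 (S)-2-methyl-3-(triethylsilyloxy)propanal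
Conditions: i-Bu2AlH (1.05 equiv), CH2Cl2, −78 °C; aq. potassium sodium tartrate; used crude
Reagents that add atoms: none
Why: Partial ester reduction stops at the aluminium hemiacetal at −78 °C, and the cold, crude aldehyde keeps its α-stereocentre.

Step 3
Reactants: 3 (S)-2-methyl-3-(triethylsilyloxy)propanal
Product: 4 (2S,3S,4S)-2,4-dimethyl-1-(triethylsilyloxy)hex-5-en-3-ol
Conditions: trans-2-butene, n-BuLi, KOt-Bu, THF, −45 °C; (−)-Ipc2BOMe [from (+)-α-pinene], −78 °C; BF3·OEt2; then 3, −78 °C; NaOH, H2O2, 0 °C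
Reagents that add atoms: (E)-crotyldiisopinocampheylborane from (+)-α-pinene (made in the flask; crotyl unit from trans-2-butene, C/C=C/C), C/C=C/CB([C@@H]1C[C@@H]2C[C@H]([C@H]1C)C2(C)C)[C@@H]1C[C@@H]2C[C@H]([C@H]1C)C2(C)C
Why: Brown crotylboration through a chair Zimmerman–Traxler transition state: the E-crotyl group gives 18,19-anti, and the (+)-α-pinene-derived ligands select the aldehyde face that gives 19S, which is also the Felkin face of the (S)-aldehyde (matched, 19,20-syn).

Step 4
Reactants: 4 (2S,3S,4S)-2,4-dimethyl-1-(triethylsilyloxy)hex-5-en-3-ol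
Product: 5 (2S,3S,4S)-3-(tert-butyldimethylsilyloxy)-2,4-dimethyl-1-(triethylsilyloxy)hex-5-ene
Conditions: TBSOTf, 2,6-lutidine, CH2Cl2, −78 to 0 °C
Reagents that add atoms: tert-butyldimethylsilyl triflate, CC(C)(C)[Si](C)(C)OS(=O)(=O)C(F)(F)F
Why: The silyl triflate silylates the hindered C19 hydroxyl; a primary TES ether survives these conditions.

Step 5
Reactants: 5 (2S,3S,4S)-3-(tert-butyldimethylsilyloxy)-2,4-dimethyl-1-(triethylsilyloxy)hex-5-ene
Product: 6 (2R,3S,4S)-3-(tert-butyldimethylsilyloxy)-2,4-dimethylhex-5-enal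
Conditions: (COCl)2, DMSO, CH2Cl2, −78 to −40 °C; i-Pr2NEt, −78 to 0 °C
Reagents that add atoms: none
Why: Swern oxidation acting directly on a primary TES ether (cleaved by the chlorosulfonium salt and oxidised in the same flask) while the secondary TBS ether stays; the hindered base and low temperature keep the α-stereocentre.

Step 6
Reactants: 6 (2R,3S,4S)-3-(tert-butyldimethylsilyloxy)-2,4-dimethylhex-5-enal
Product: 7 methyl (2Z,4S,5S,6S)-5-(tert-butyldimethylsilyloxy)-2,4,6-trimethylocta-2,7-dienoate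
Conditions: (CF3CH2O)2P(O)CH(CH3)CO2CH3, KN(SiMe3)2, 18-crown-6, THF, −78 °C
Reagents that add atoms: methyl 2-[bis(2,2,2-trifluoroethoxy)phosphoryl]propanoate, COC(=O)C(C)P(=O)(OCC(F)(F)F)OCC(F)(F)F
Why: Still–Gennari olefination: the electron-poor phosphonate eliminates fast from the kinetic adduct and gives the Z-trisubstituted enoate (C21=C22) without epimerising C20 at −78 °C.

Step 7
Reactants: 7 methyl (2Z,4S,5S,6S)-5-(tert-butyldimethylsilyloxy)-2,4,6-trimethylocta-2,7-dienoate
Product: 8 (2Z,4S,5S,6S)-5-(tert-butyldimethylsilyloxy)-2,4,6-trimethylocta-2,7-dien-1-ol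
Conditions: i-Bu2AlH (2.5 equiv), CH2Cl2, −78 °C
Reagents that add atoms: none
Why: 1,2-Reduction of the enoate to the allylic alcohol with retention of the Z-geometry.

Step 8
Reactants: 8 (2Z,4S,5S,6S)-5-(tert-butyldimethylsilyloxy)-2,4,6-trimethylocta-2,7-dien-1-ol; 9 (E)-but-2-enal (5 equiv)
Product: 10 (2E,4S,5S,6S,7Z)-5-(tert-butyldimethylsilyloxy)-9-hydroxy-4,6,8-trimethylnona-2,7-dienal
Conditions: second-generation Hoveyda–Grubbs catalyst (5 mol %), CH2Cl2, 40 °C
Reagents that add atoms: none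
Why: Olefin cross-metathesis of the only monosubstituted alkene with crotonaldehyde gives the E-enal (C16=C17); the trisubstituted Z-alkene does not react.

Step 9
Reactants: 10 (2E,4S,5S,6S,7Z)-5-(tert-butyldimethylsilyloxy)-9-hydroxy-4,6,8-trimethylnona-2,7-dienal
Product: 11 (2Z,4S,5S,6S,7E,9S)-5-(tert-butyldimethylsilyloxy)-2,4,6-trimethyldodeca-2,7,11-triene-1,9-diol
Conditions: allylMgBr, (−)-Ipc2BOMe [from (+)-α-pinene], Et2O, 0 °C; then 10 (reagent 2.5 equiv), −78 °C; NaOH, H2O2
Reagents that add atoms: allyldiisopinocampheylborane from (+)-α-pinene (made in the flask from allylmagnesium bromide, C=CC[Mg]Br), C=CCB([C@@H]1C[C@@H]2C[C@H]([C@H]1C)C2(C)C)[C@@H]1C[C@@H]2C[C@H]([C@H]1C)C2(C)C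
Why: Brown allylboration (chair transition state) adds 1,2 to the enal and sets C15 as S, the sense this reagent gives with aryl and alkenyl aldehydes; the excess covers the free primary hydroxyl.

Step 10
Reactants: 11 (2Z,4S,5S,6S,7E,9S)-5-(tert-butyldimethylsilyloxy)-2,4,6-trimethyldodeca-2,7,11-triene-1,9-diol; 12 3-methylbut-3-en-2-one (10 equiv)
Product: 13 (3E,6S,7E,9S,10S,11S,12Z)-10-(tert-butyldimethylsilyloxy)-6,14-dihydroxy-3,9,11,13-tetramethyltetradeca-3,7,12-trien-2-one
Conditions: second-generation Hoveyda–Grubbs catalyst (10 mol %), CH2Cl2, 40 °C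
Reagents that add atoms: none
Why: Cross-metathesis of a terminal alkene with a 1,1-disubstituted enone (as with methacrolein) gives the E-trisubstituted enone (C12=C13) and installs the C10 methyl ketone; the doubly branched internal alkene and the trisubstituted alkene are too hindered to compete.

Step 11
Reactants: 14 methyl (R)-3-hydroxy-2-methylpropanoate
Product: 15 methyl (R)-3-(tert-butyldimethylsilyloxy)-2-methylpropanoate
Conditions: TBSCl, imidazole, DMF, 25 °C
Reagents that add atoms: tert-butyldimethylsilyl chloride, CC(C)(C)[Si](C)(C)Cl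
Why: Standard silylation of the primary alcohol (future C9 oxygen).

Step 12
Reactants: 15 methyl (R)-3-(tert-butyldimethylsilyloxy)-2-methylpropanoate
Product: 16 (R)-3-(tert-butyldimethylsilyloxy)-2-methylpropanal
Conditions: i-Bu2AlH (1.05 equiv), CH2Cl2, −78 °C; used crude
Reagents that add atoms: none
Why: Partial ester reduction at −78 °C, as in step 2.

Step 13
Reactants: 16 (R)-3-(tert-butyldimethylsilyloxy)-2-methylpropanal
Product: 17 tert-butyl{[(2S,3E)-4-iodo-2-methylbut-3-en-1-yl]oxy}dimethylsilane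
Conditions: CrCl2 (6 equiv), CHI3 (2 equiv), THF/dioxane, 0 to 25 °C
Reagents that add atoms: iodoform, IC(I)I
Why: Takai olefination gives the E-vinyl iodide (C6=C7) under non-basic conditions that leave the α-stereocentre (C8) intact.

Step 14
Reactants: 17 tert-butyl{[(2S,3E)-4-iodo-2-methylbut-3-en-1-yl]oxy}dimethylsilane
Product: 18 (2S,3E)-4-iodo-2-methylbut-3-en-1-ol
Conditions: HF·pyridine, THF, 0 °C
Reagents that add atoms: none
Why: Fluoride cleavage of the primary silyl ether; the vinyl iodide is inert.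

Step 15
Reactants: 18 (2S,3E)-4-iodo-2-methylbut-3-en-1-ol
Product: 19 (2S,3E)-4-iodo-2-methylbut-3-enal
Conditions: Dess–Martin periodinane, pyridine, CH2Cl2, 0 °C; filtered cold and used at once
Reagents that add atoms: none
Why: Dess–Martin oxidation under buffered, non-enolising conditions gives the β,γ-unsaturated α-methyl aldehyde without epimerisation or conjugation if it is used immediately.

Step 16
Reactants: 13 C10–C23 methyl ketone; 19 (2S,3E)-4-iodo-2-methylbut-3-enal (1.3 equiv)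
Product: 21 C6–C23 iodo triol (6-iodo; 9-OH; 15-OH; 23-OH; 19-OTBS; 11-oxo; 6E,12E,16E,21Z; 8S,9S,15S,18S,19S,20S), via tris-TMS dienol ether 20 (not isolated)
Conditions: LiN(SiMe3)2, Me3SiCl, THF, −78 °C; pentane filtration; then 19, BF3·OEt2, CH2Cl2, −78 °C; citric acid, MeOH, 0 °C
Reagents that add atoms: none
Why: Mukaiyama aldol through an open transition state: C10 of the 2-siloxydiene adds to the BF3-activated aldehyde anti to the vinyl group (Felkin–Anh), setting C9 as S with 8,9-syn; the non-basic conditions do not enolise the labile aldehyde, and the two hydroxyls travel as TMS ethers that the acidic work-up removes.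

Step 17
Reactants: 21 C6–C23 iodo triol
Product: 22 C6–C23 iodo Z-enal diol (C23 aldehyde; 9-OH; 15-OH; 19-OTBS; otherwise as 21)
Conditions: Cu(MeCN)4OTf (5 mol %), 2,2'-bipyridine, TEMPO, N-methylimidazole, air, MeCN, 25 °C
Reagents that add atoms: none
Why: Stahl aerobic oxidation: the Cu/TEMPO system oxidises only the primary allylic alcohol, leaves both secondary alcohols alone and keeps the Z-geometry of the enal.

Step 18
Reactants: 22 C6–C23 iodo Z-enal diol
Product: 23 C6–C23 iodo Z-enal tris-TBS ether (9-OTBS; 15-OTBS; 19-OTBS)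
Conditions: TBSOTf (3 equiv), 2,6-lutidine, CH2Cl2, −78 °C
Reagents that add atoms: tert-butyldimethylsilyl triflate, CC(C)(C)[Si](C)(C)OS(=O)(=O)C(F)(F)F
Why: Silyl triflate protection of both secondary alcohols; at −78 °C with the weak base neither the enal nor the C11 ketone is enolised.

Step 19
Reactants: 23 C6–C23 iodo Z-enal tris-TBS ether; 12 3-methylbut-3-en-2-one (3 equiv)
Product: 25 C6–C23 iodide with the C23 carbinol and the C5'–C8' isopropenyl ketone (C23-OH; C6'=O; epimers at C23), via lithium enolate 24 (not isolated)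
Conditions: LiN(i-Pr)2, THF, −78 °C (12 added slowly); then 23, −78 °C, 20 min; AcOH quench at −78 °C
Reagents that add atoms: none
Why: Kinetic lithium enolate aldol: the CH2 terminus of the cross-conjugated enolate adds 1,2 to the aldehyde far faster than to the C11 ketone at −78 °C; the new C23 centre is an unimportant epimer mixture.

Step 20
Reactants: 26 (Z)-3-iodoprop-2-enoic acid; 27 2-amino-3-chlorophenol
Product: 29 (Z)-N-(2-chloro-6-hydroxyphenyl)-3-iodoprop-2-enamide, via acid chloride 28 (not isolated)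
Conditions: (COCl)2, cat. DMF, CH2Cl2, 0 °C; then 27, pyridine, THF, −20 °C
Reagents that add atoms: none
Why: Acid chloride amidation: the aniline nitrogen is acylated in preference to the phenol oxygen, and working cold keeps the Z-iodoalkene.

Step 21
Reactants: 30 acetylene; 31 hexamethylditin
Product: 32 (Z)-1,2-bis(trimethylstannyl)ethene
Conditions: Pd(PPh3)4 (2 mol %), dioxane, 60 °C
Reagents that add atoms: none
Why: Palladium-catalysed syn-distannation of an alkyne: Sn–Sn oxidative addition and cis insertion of acetylene give only the Z-isomer.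

Step 22
Reactants: 29 (Z)-N-(2-chloro-6-hydroxyphenyl)-3-iodoprop-2-enamide; 32 (Z)-1,2-bis(trimethylstannyl)ethene (3 equiv)
Product: 33 (2Z,4Z)-N-(2-chloro-6-hydroxyphenyl)-5-(trimethylstannyl)penta-2,4-dienamide
Conditions: PdCl2(MeCN)2 (5 mol %), DMF, 25 °C, dark
Reagents that add atoms: none
Why: Stille coupling with retention at both alkene carbons; the excess of 32 stops the reaction after one coupling and gives the Z,Z-dienylstannane.

Step 23
Reactants: 25 C6–C23 iodide; 33 (2Z,4Z)-N-(2-chloro-6-hydroxyphenyl)-5-(trimethylstannyl)penta-2,4-dienamide (1.3 equiv)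
Product: 34 seco anilide (full C1–C23 chain with C5'–C8' enone; N-(2-chloro-6-hydroxyphenyl) amide; 2Z,4Z,6E,12E,16E,21Z; C23-OH)
Conditions: Pd2(dba)3 (10 mol %), AsPh3 (40 mol %), DMF/THF, 25 °C, dark
Reagents that add atoms: none
Why: Stille coupling (AsPh3-accelerated, room temperature) joins C5 to C6 with retention, so the 2Z,4Z,6E-triene follows from the geometry of the two partners.

Step 24
Reactants: 34 seco anilide
Product: 35 seco 2-amido-3-chloro-1,4-benzoquinone (ring A formed; C23-OH)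
Conditions: (KSO3)2NO (3 equiv), KH2PO4, methyltrioctylammonium chloride (cat.), CH2Cl2/H2O, 25 °C
Reagents that add atoms: potassium nitrosodisulfonate, [K+].[K+].[O]N(S(=O)(=O)[O-])S(=O)(=O)[O-]
Why: Teuber oxidation: the nitrosodisulfonate radical oxidises the phenol at its free para position to the p-quinone and does not attack alkenes, silyl ethers or the secondary carbinol.

Step 25
Reactants: 35 seco 2-amido-3-chloro-1,4-benzoquinone
Product: 36 seco amidoquinone 1,3-diketone (C23=O and C6'=O; enolised)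
Conditions: Dess–Martin periodinane (1.5 equiv), pyridine, CH2Cl2, 0 °C, 30 min; rapid filtration, used at once
Reagents that add atoms: none
Why: Dess–Martin oxidation of the allylic C23 carbinol to the 1,3-diketone under buffered conditions; short contact and a small excess avoid oxidation of the diketone methylene.

Step 26
Reactants: 36 seco amidoquinone 1,3-diketone
Product: 39 9,15,19-tris-O-TBS derivative of the target, via TMS dienol ether 37 (not isolated), via Diels–Alder adduct 38 (not isolated)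
Conditions: N,O-bis(trimethylsilyl)acetamide (5 equiv), toluene (0.5 mM), 80 °C, 24–48 h; then MnO2 (excess), 25 °C, air; SiO2
Reagents that add atoms: none
Why: Proposed new method: neutral silylation of the diketone enol gives the 1-acyl-2-siloxy-3-methyl diene 37, whose nucleophilic terminus C5' attacks the more electrophilic quinone carbon (β to the C=O that the amide nitrogen does not deactivate and that the N–H hydrogen-bonds), so the intramolecular [4+2] at high dilution closes ring B and the 29-membered ring C with the acyl group peri to the chlorine-side carbonyl, after which MnO2 dehydrogenates adduct 38 (via enolisation to the hydroquinone and oxidation of the 5,8-dihydro ring) to the naphthoquinone and the aryl TMS ether falls off on silica; the closest known reactions are Diels–Alder additions of 2-acylamino-1,4-benzoquinones and of silyl enol ethers of Nazarov-type vinyl 1,3-dicarbonyls, macrocyclising intramolecular Diels–Alder reactions, and MnO2 aromatisation of quinone cycloadducts.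

Step 27
Reactants: 39 9,15,19-tris-O-TBS derivative of the target
Product: 40 CNP0257532.2
Conditions: HF·pyridine, pyridine, THF, 0 to 25 °C
Reagents that add atoms: none
Why: Buffered fluoride cleavage of the three secondary TBS ethers spares the β-hydroxy ketone, the enones and the quinone; no stereocentre is affected.

**Compound list**
1 | methyl (S)-3-hydroxy-2-methylpropanoate | OC[C@H](C)C(=O)OC | starting material
2 | methyl (S)-2-methyl-3-(triethylsilyloxy)propanoate | CC[Si](CC)(CC)OC[C@H](C)C(=O)OC | intermediate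
3 | (S)-2-methyl-3-(triethylsilyloxy)propanal | CC[Si](CC)(CC)OC[C@H](C)C=O | intermediate
4 | (2S,3S,4S)-2,4-dimethyl-1-(triethylsilyloxy)hex-5-en-3-ol | CC[Si](CC)(CC)OC[C@H](C)[C@@H](O)[C@@H](C)C=C | intermediate
5 | (2S,3S,4S)-3-(tert-butyldimethylsilyloxy)-2,4-dimethyl-1-(triethylsilyloxy)hex-5-ene | CC[Si](CC)(CC)OC[C@H](C)[C@@H](O[Si](C)(C)C(C)(C)C)[C@@H](C)C=C | intermediate
6 | (2R,3S,4S)-3-(tert-butyldimethylsilyloxy)-2,4-dimethylhex-5-enal | O=C[C@H](C)[C@@H](O[Si](C)(C)C(C)(C)C)[C@@H](C)C=C | intermediate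
7 | methyl (2Z,4S,5S,6S)-5-(tert-butyldimethylsilyloxy)-2,4,6-trimethylocta-2,7-dienoate | C/C(C(=O)OC)=C/[C@H](C)[C@@H](O[Si](C)(C)C(C)(C)C)[C@@H](C)C=C | intermediate
8 | (2Z,4S,5S,6S)-5-(tert-butyldimethylsilyloxy)-2,4,6-trimethylocta-2,7-dien-1-ol | C/C(CO)=C/[C@H](C)[C@@H](O[Si](C)(C)C(C)(C)C)[C@@H](C)C=C | intermediate
9 | (E)-but-2-enal (crotonaldehyde) | C/C=C/C=O | starting material
10 | (2E,4S,5S,6S,7Z)-5-(tert-butyldimethylsilyloxy)-9-hydroxy-4,6,8-trimethylnona-2,7-dienal | C/C(CO)=C/[C@H](C)[C@@H](O[Si](C)(C)C(C)(C)C)[C@@H](C)/C=C/C=O | intermediate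
11 | (2Z,4S,5S,6S,7E,9S)-5-(tert-butyldimethylsilyloxy)-2,4,6-trimethyldodeca-2,7,11-triene-1,9-diol | C/C(CO)=C/[C@H](C)[C@@H](O[Si](C)(C)C(C)(C)C)[C@@H](C)/C=C/[C@@H](O)CC=C | intermediate
12 | 3-methylbut-3-en-2-one | CC(=O)C(C)=C | starting material
13 | C10–C23 methyl ketone, (3E,6S,7E,9S,10S,11S,12Z)-10-(tert-butyldimethylsilyloxy)-6,14-dihydroxy-3,9,11,13-tetramethyltetradeca-3,7,12-trien-2-one | C/C(CO)=C/[C@H](C)[C@@H](O[Si](C)(C)C(C)(C)C)[C@@H](C)/C=C/[C@@H](O)C/C=C(\C)C(C)=O | intermediate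
14 | methyl (R)-3-hydroxy-2-methylpropanoate | OC[C@@H](C)C(=O)OC | starting material
15 | methyl (R)-3-(tert-butyldimethylsilyloxy)-2-methylpropanoate | CC(C)(C)[Si](C)(C)OC[C@@H](C)C(=O)OC | intermediate
16 | (R)-3-(tert-butyldimethylsilyloxy)-2-methylpropanal | CC(C)(C)[Si](C)(C)OC[C@@H](C)C=O | intermediate
17 | tert-butyl{[(2S,3E)-4-iodo-2-methylbut-3-en-1-yl]oxy}dimethylsilane | CC(C)(C)[Si](C)(C)OC[C@@H](C)/C=C/I | intermediate
18 | (2S,3E)-4-iodo-2-methylbut-3-en-1-ol | OC[C@@H](C)/C=C/I | intermediate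
19 | (2S,3E)-4-iodo-2-methylbut-3-enal | O=C[C@@H](C)/C=C/I | intermediate
20 | tris-TMS dienol ether of 13 (TMS ethers at C15-O and C23-O, TMS enol ether C10=C11) | C/C(CO[Si](C)(C)C)=C/[C@H](C)[C@@H](O[Si](C)(C)C(C)(C)C)[C@@H](C)/C=C/[C@@H](O[Si](C)(C)C)C/C=C(\C)C(=C)O[Si](C)(C)C | intermediate
21 | C6–C23 iodo triol (6-iodo; 9,15,23-triol; 19-OTBS; 11-ketone; 6E,12E,16E,21Z; 8S,9S,15S,18S,19S,20S) | C/C(CO)=C/[C@H](C)[C@@H](O[Si](C)(C)C(C)(C)C)[C@@H](C)/C=C/[C@@H](O)C/C=C(\C)C(=O)C[C@H](O)[C@@H](C)/C=C/I | intermediate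
22 | C6–C23 iodo Z-enal diol (C23 aldehyde; 9,15-diol; 19-OTBS; stereodescriptors as 21) | C/C(C=O)=C/[C@H](C)[C@@H](O[Si](C)(C)C(C)(C)C)[C@@H](C)/C=C/[C@@H](O)C/C=C(\C)C(=O)C[C@H](O)[C@@H](C)/C=C/I | intermediate
23 | C6–C23 iodo Z-enal tris-TBS ether (9,15,19-tris-OTBS) | C/C(C=O)=C/[C@H](C)[C@@H](O[Si](C)(C)C(C)(C)C)[C@@H](C)/C=C/[C@@H](O[Si](C)(C)C(C)(C)C)C/C=C(\C)C(=O)C[C@H](O[Si](C)(C)C(C)(C)C)[C@@H](C)/C=C/I | intermediate
24 | lithium 3-methylbuta-1,3-dien-2-olate (kinetic enolate of 12) | [Li]OC(=C)C(C)=C | intermediate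
25 | C6–C23 iodide carrying C23-OH and the C5'–C8' isopropenyl ketone (C23 epimers; 8S,9S,15S,18S,19S,20S) | C/C(C(O)CC(=O)C(C)=C)=C/[C@H](C)[C@@H](O[Si](C)(C)C(C)(C)C)[C@@H](C)/C=C/[C@@H](O[Si](C)(C)C(C)(C)C)C/C=C(\C)C(=O)C[C@H](O[Si](C)(C)C(C)(C)C)[C@@H](C)/C=C/I | intermediate
26 | (Z)-3-iodoprop-2-enoic acid | OC(=O)/C=C\I | starting material
27 | 2-amino-3-chlorophenol | Nc1c(O)cccc1Cl | starting material
28 | (Z)-3-iodoprop-2-enoyl chloride | ClC(=O)/C=C\I | intermediate
29 | (Z)-N-(2-chloro-6-hydroxyphenyl)-3-iodoprop-2-enamide | O=C(/C=C\I)Nc1c(O)cccc1Cl | intermediate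
30 | acetylene | C#C | starting material
31 | hexamethylditin | C[Sn](C)(C)[Sn](C)(C)C | starting material
32 | (Z)-1,2-bis(trimethylstannyl)ethene | C[Sn](C)(C)/C=C\[Sn](C)(C)C | intermediate
33 | (2Z,4Z)-N-(2-chloro-6-hydroxyphenyl)-5-(trimethylstannyl)penta-2,4-dienamide | C[Sn](C)(C)/C=C\C=C/C(=O)Nc1c(O)cccc1Cl | intermediate
34 | seco anilide (C1–C23 chain plus C5'–C8' enone; N-(2-chloro-6-hydroxyphenyl) amide; C23-OH; 2Z,4Z,6E,12E,16E,21Z; 8S,9S,15S,18S,19S,20S) | C/C(C(O)CC(=O)C(C)=C)=C/[C@H](C)[C@@H](O[Si](C)(C)C(C)(C)C)[C@@H](C)/C=C/[C@@H](O[Si](C)(C)C(C)(C)C)C/C=C(\C)C(=O)C[C@H](O[Si](C)(C)C(C)(C)C)[C@@H](C)/C=C/C=C\C=C/C(=O)Nc1c(O)cccc1Cl | intermediate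
35 | seco 2-amido-3-chloro-1,4-benzoquinone (as 34 with ring A oxidised; C23-OH) | C/C(C(O)CC(=O)C(C)=C)=C/[C@H](C)[C@@H](O[Si](C)(C)C(C)(C)C)[C@@H](C)/C=C/[C@@H](O[Si](C)(C)C(C)(C)C)C/C=C(\C)C(=O)C[C@H](O[Si](C)(C)C(C)(C)C)[C@@H](C)/C=C/C=C\C=C/C(=O)NC1=C(Cl)C(=O)C=CC1=O | intermediate
36 | seco amidoquinone 1,3-diketone (C23 and C6' ketones) | C/C(C(=O)CC(=O)C(C)=C)=C/[C@H](C)[C@@H](O[Si](C)(C)C(C)(C)C)[C@@H](C)/C=C/[C@@H](O[Si](C)(C)C(C)(C)C)C/C=C(\C)C(=O)C[C@H](O[Si](C)(C)C(C)(C)C)[C@@H](C)/C=C/C=C\C=C/C(=O)NC1=C(Cl)C(=O)C=CC1=O | intermediate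
37 | TMS dienol ether of 36 (Z enol ether C5'=C6'-OTMS, diene C5'=C6'–C7'=C8') | C/C(C(=O)/C=C(\O[Si](C)(C)C)C(C)=C)=C/[C@H](C)[C@@H](O[Si](C)(C)C(C)(C)C)[C@@H](C)/C=C/[C@@H](O[Si](C)(C)C(C)(C)C)C/C=C(\C)C(=O)C[C@H](O[Si](C)(C)C(C)(C)C)[C@@H](C)/C=C/C=C\C=C/C(=O)NC1=C(Cl)C(=O)C=CC1=O | intermediate
38 | macrocyclic Diels–Alder adduct (rings B and C closed; cis-fused enedione, TMS enol ether; new sp3 centres unassigned, lost on aromatisation) | C/C1=C/[C@H](C)[C@@H](O[Si](C)(C)C(C)(C)C)[C@@H](C)/C=C/[C@@H](O[Si](C)(C)C(C)(C)C)C/C=C(\C)C(=O)C[C@H](O[Si](C)(C)C(C)(C)C)[C@@H](C)/C=C/C=C\C=C/C(=O)NC2=C(Cl)C(=O)C3C(CC(C)=C(O[Si](C)(C)C)C3C1=O)C2=O | intermediate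
39 | 9,15,19-tris-O-(tert-butyldimethylsilyl) derivative of the target | C/C1=C/[C@H](C)[C@@H](O[Si](C)(C)C(C)(C)C)[C@@H](C)/C=C/[C@@H](O[Si](C)(C)C(C)(C)C)C/C=C(\C)C(=O)C[C@H](O[Si](C)(C)C(C)(C)C)[C@@H](C)/C=C/C=C\C=C/C(=O)NC2=C(Cl)C(=O)c3c(cc(C)c(O)c3C1=O)C2=O | intermediate
40 | CNP0257532.2 (2Z,4Z,6E,12E,16E,21Z; 8S,9S,15S,18S,19S,20S) | C/C1=C/[C@H](C)[C@@H](O)[C@@H](C)/C=C/[C@@H](O)C/C=C(\C)C(=O)C[C@H](O)[C@@H](C)/C=C/C=C\C=C/C(=O)NC2=C(Cl)C(=O)c3c(cc(C)c(O)c3C1=O)C2=O | target

**Step count**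
Total steps: 27. Longest linear sequence: 19 (steps 1–10, 16–19, 23–27).

**Three steps most likely to fail**

Step 26 (macrocyclising Diels–Alder reaction and aromatisation). The acyl-substituted siloxydiene is only moderately reactive, the ring being closed is 29-membered, and 36 can cyclise through its enol oxygen or oligomerise. The fallback sets out from 25 and 33 and comes back at 39. It builds ring B intermolecularly, where concentration and excess dienophile can drive the cycloaddition, and closes ring C by a Stille macrocyclisation. Dess–Martin periodinane converts 25 into C23-keto iodide F1. (KSO3)2NO converts 33 into stannyl dienamido quinone F2. F1 is silylated with N,O-bis(trimethylsilyl)acetamide and heated with F2 (3 equiv) at 0.5 M in toluene at 60 °C, then treated with MnO2, to give seco naphthoquinone F3, which carries the C6 vinyl iodide and the C5 stannane. Pd2(dba)3 and AsPh3 in DMF at 1 mM then join C5 to C6 and give 39.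

Step 24 (late phenol-to-quinone oxidation). The lipophilic substrate needs phase transfer, ortho-oxidation can compete, and the radical oxidant meets a polyene. The fallback sets out from 34 and comes back at 36, skipping 35. Dess–Martin periodinane (4 equiv) with water (2 equiv) in CH2Cl2 takes the o-hydroxyanilide through its o-imidoquinone; water adds para to the ring oxygen and a further equivalent of the reagent gives the p-quinone, while the C23 carbinol is oxidised to the ketone in the same flask. This is a hypervalent-iodine route with no aqueous radical oxidant.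

Step 23 (Stille union to the 2Z,4Z,6E-trienamide). It depends on the sensitive Z,Z-dienylstannane 33 (protodestannylation, Z-to-E erosion), and the free phenol and amide can slow transmetalation. The fallback sets out from 29 and 25 and comes back at 34. It replaces the stannane by an alkyne that is reduced after the union. Sonogashira coupling of 29 with trimethylsilylacetylene (PdCl2(PPh3)2, CuI, Et3N) gives silyl enynamide F4. K2CO3 in MeOH gives terminal enynamide F5. Sonogashira coupling of F5 with 25 gives dienynamide F6. Zinc activated with Cu(OAc)2 and AgNO3 in MeOH/H2O reduces the C4–C5 triple bond to the Z-alkene and gives 34.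

**Further compounds**
F1 | step 26 | C23-keto iodide (25 with the C23 carbinol oxidised to the ketone) | C/C(C(=O)CC(=O)C(C)=C)=C/[C@H](C)[C@@H](O[Si](C)(C)C(C)(C)C)[C@@H](C)/C=C/[C@@H](O[Si](C)(C)C(C)(C)C)C/C=C(\C)C(=O)C[C@H](O[Si](C)(C)C(C)(C)C)[C@@H](C)/C=C/I
F2 | step 26 | (2Z,4Z)-N-(2-chloro-3,6-dioxocyclohexa-1,4-dien-1-yl)-5-(trimethylstannyl)penta-2,4-dienamide | C[Sn](C)(C)/C=C\C=C/C(=O)NC1=C(Cl)C(=O)C=CC1=O
F3 | step 26 | seco naphthoquinone (rings A and B complete; C23 ketone on ring position 5; chain ending in the C6 vinyl iodide; stannyl dienamide on N) | C[Sn](C)(C)/C=C\C=C/C(=O)NC1=C(Cl)C(=O)c2c(cc(C)c(O)c2C(=O)/C(C)=C\[C@H](C)[C@@H](O[Si](C)(C)C(C)(C)C)[C@@H](C)/C=C/[C@@H](O[Si](C)(C)C(C)(C)C)C/C=C(\C)C(=O)C[C@H](O[Si](C)(C)C(C)(C)C)[C@@H](C)/C=C/I)C1=O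
F0 | step 24 | none | none
F4 | step 23 | (Z)-N-(2-chloro-6-hydroxyphenyl)-5-(trimethylsilyl)pent-2-en-4-ynamide | C[Si](C)(C)C#C/C=C\C(=O)Nc1c(O)cccc1Cl
F5 | step 23 | (Z)-N-(2-chloro-6-hydroxyphenyl)pent-2-en-4-ynamide | C#C/C=C\C(=O)Nc1c(O)cccc1Cl
F6 | step 23 | 4,5-didehydro analogue of 34 (2Z,6E-dien-4-ynamide) | C/C(C(O)CC(=O)C(C)=C)=C/[C@H](C)[C@@H](O[Si](C)(C)C(C)(C)C)[C@@H](C)/C=C/[C@@H](O[Si](C)(C)C(C)(C)C)C/C=C(\C)C(=O)C[C@H](O[Si](C)(C)C(C)(C)C)[C@@H](C)/C=C/C#C/C=C\C(=O)Nc1c(O)cccc1Cl
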